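An easy step first: read a slope off two readings.

| flask | starting material | gas | enzyme | remark | time |
|---|---|---|---|---|---|
| ochre | 0.010 M | 6.6 mM (held) | 0.01 mol% (in portions, 4) | run made earlier; portions every 4.0 min |  |
| violet | 0.040 M | 6.6 mM (held) | 0.01 mol% (in portions, 4) | run made earlier; portions every 4.0 min |  |
| green | 0.020 M | 6.6 mM (held) | 0.015 mol% (in portions, 4) | run made earlier; portions every 4.0 min |  |
| flask | 0.020 M | 6.6 mM (held) | 0.01 mol% (in portions, 4) | the portions of enzyme follow each other after 4.0 min, the first at the start | 1.0 h |

- ochre (time / min: product / %): 20.0: 35.8; 40.0: 76.4; 50.0: 87.3; 80.0: 98.5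
- violet (time / min: product / %): 10.0: 11.4; 25.0: 32.2; 50.0: 65.4; 80.0: 99.0
- green (time / min: product / %): 6.00: 6.7; 12.0: 22.3; 30.0: 69.8; 80.0: 100.3

(readings scatter by 0.5 percentage points)

- the numbers in the tables scatter by 0.5 percentage points (one standard deviation)
- at the start none of the gas is in solution

1. how much product the flask holds at 1.0 h, in percent of the starting material charged
2. concentration of second substrate at 1.0 h, in M

What rate does the violet run hold through mid-run? Between 25.0 min and 50.0 min product rises at 0.531 mM/min. Between 10.0 min and 25.0 min it rises at 0.555 mM/min, which is faster, so the first figure is a mid-run reading and no peak.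

And in the green run? Between 12.0 min and 30.0 min it rises at 0.528 mM/min.

What do you make of that? Violet holds 1.33 times the enzyme of green, yet the slopes match. So I read gas crossing into second substrate as the rate-limiting step there, and I call the violet mid-run slope the read supply rate.

What does it give for this flask? Charge over read supply rate: 37.7 min. I call this the supply time, the time gas crossing at that rate takes to deliver one equivalent. It is shorter than the 1.0 h allowed.

But a supply rate is no promise. Can the enzyme keep up? The flask needs a mean of 0.333 mM/min. The ochre run, with half the flask's enzyme, climbs at 0.203 mM/min. If rate goes with enzyme, the flask manages 0.406 mM/min, which is above the need.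

Your commitment? A flask close to its full charge of product, with no figure for [second substrate].

The forecast gives figures: 94.5% of product and 0.0042 M of second substrate, holding that “gas transfer is limiting” in mid-run.

The flask gives 98.4% of product and [second substrate] of 0.00448 M, within the forecast's margins.

    gas ⇌ second substrate, rate k1*(csat - [second substrate]) (kL = 0.00150 /s)
    ternary complex → enzyme + product (k = 9.80 /s)
    starting material + enzyme ⇌ starting complex (K = 450 /M, k = 1600 /M/s)
    second substrate + starting complex ⇌ ternary complex (K = 3100 /M, k = 11000 /M/s)

Starting material stands at 1.59% of its charge at 1.00 h. With 0.080 M of starting material the supply time becomes 151 min, longer than 1.0 h. Crossing at the read supply rate delivers 39.7% of that charge in this time, and that neighbour flask holds 42.8% of product at 1.00 h.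

All runs come from a simulation for substances that don't exist; the scatter is artificial.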